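**Retrosynthetic overview**
- The target is an upper trans-4-aryl-isoflavan (benzo ring A, pyran ring C, pendant ring B) whose C4 is bonded to the pendant ring F of a lower isoflavan (benzo ring D, pyran ring E). The last step is hydrogenolysis of four benzyl ethers and of a chlorine steering group on ring D.
- Ring C is closed last by a chiral-acid-catalysed [4+2] of an o-quinone methide (ring A + C4 carrying ring F) with an (E)-β-ethoxystyrene (ring B + C3 + C2), then C2 deoxygenation. The C4–ring F bond comes from an aryllithium/salicylaldehyde addition.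
- Ring E is closed and ring D attached in one operation: aryne + 2-arylacrolein → isoflav-3-ene (carbonyl [2+2], ring opening, oxa-6π). Asymmetric hydrogenation then sets its C3.
- Enabling feature: ring D carries the ring E atoms O1 and C4 on adjacent carbons C8a and C4a, the footprint of an aryne 1,2-difunctionalisation. C2 and C4 of ring E are both CH2 and flank the aryl-bearing C3, so C4–C3(aryl)–C2 plus O1 is a 2-arylacrolein (CHO carbon → C4, =CH2 → C2, carbonyl O → O1).
- Ring order: E (step 8), then C (step 14).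

Key step: step 8

Remark: the catalyst enantiomer named in step 9 is chosen by analogy with the closest precedents; if a model run shows the opposite facial sense, the antipodal catalyst is taken and nothing else changes.

Step 1
Reactants: 1 3-hydroxy-5-methoxybenzaldehyde
Product: 2 2-bromo-5-hydroxy-3-methoxybenzaldehyde
Conditions: NBS (1.0 equiv), MeCN, −20 → 0 °C
Reagents that add atoms: N-bromosuccinimide, O=C1CCC(=O)N1Br
Why: Electrophilic aromatic bromination: the free phenol directs para, and that position (between CHO and OMe) is also activated by the methoxy group, so it should be brominated in preference to the two sites ortho to OH (any minor isomer is removed by chromatography); no stereocentre.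

Step 2
Reactants: 2 2-bromo-5-hydroxy-3-methoxybenzaldehyde
Product: 3 5-(benzyloxy)-2-bromo-3-methoxybenzaldehyde
Conditions: BnBr, K2CO3, DMF, 25 °C
Reagents that add atoms: benzyl bromide, BrCc1ccccc1
Why: Williamson ether synthesis on the phenolate; the benzyl ether survives every later step and falls in the final hydrogenolysis.

Step 3
Reactants: 3 5-(benzyloxy)-2-bromo-3-methoxybenzaldehyde
Product: 5 2-[5-(benzyloxy)-2-bromo-3-methoxyphenyl]acetaldehyde, via enol ether 4 (not isolated)
Conditions: Ph3P(CH2OMe)Cl, KOtBu, THF, 0 → 25 °C; then 2 M aq. HCl, THF, 40 °C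
Reagents that add atoms: (methoxymethyl)triphenylphosphonium chloride, COC[P+](c1ccccc1)(c1ccccc1)c1ccccc1.[Cl-]; water, O
Why: Wittig methoxymethylenation of the non-enolisable aldehyde followed by acid hydrolysis of the enol ether is the standard one-carbon homologation to an arylacetaldehyde; the aryl bromide and the benzyl ether are inert.

Step 4
Reactants: 5 2-[5-(benzyloxy)-2-bromo-3-methoxyphenyl]acetaldehyde
Product: 6 2-[5-(benzyloxy)-2-bromo-3-methoxyphenyl]prop-2-enal
Conditions: CH2O (37% aq.), pyrrolidine (10 mol %), EtCO2H (10 mol %), i-PrOH, 45 °C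
Reagents that add atoms: formaldehyde, C=O
Why: Amine/acid-catalysed Mannich condensation with formaldehyde and elimination (organocatalytic α-methylenation) converts the arylacetaldehyde into the 2-arylacrolein, which the twisted ortho-bromoaryl group should stabilise against dimerisation and which is used directly.

Step 5
Reactants: 7 4-(benzyloxy)phenol
Product: 8 4-(benzyloxy)-2-chlorophenol
Conditions: SO2Cl2 (1.0 equiv), i-Bu2NH (cat.), toluene, 0 → 25 °C
Reagents that add atoms: sulfuryl chloride, O=S(=O)(Cl)Cl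
Why: Amine-catalysed electrophilic chlorination goes ortho to the free phenol because the para position is blocked by the benzyloxy group.

Step 6
Reactants: 8 4-(benzyloxy)-2-chlorophenol
Product: 9 4-(benzyloxy)-2-bromo-6-chlorophenol
Conditions: NBS (1.0 equiv), i-Pr2NH (cat.), CH2Cl2, 0 °C
Reagents that add atoms: N-bromosuccinimide, O=C1CCC(=O)N1Br
Why: Electrophilic bromination at the only remaining position ortho to the phenol installs the bromine that will be exchanged for silicon, while chlorine stays as the regiochemical control element of the aryne.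

Step 7
Reactants: 9 4-(benzyloxy)-2-bromo-6-chlorophenol
Product: 12 4-(benzyloxy)-2-chloro-6-(trimethylsilyl)phenyl trifluoromethanesulfonate, via aryl silyl ether 10 (not isolated), via lithium phenolate 11 (not isolated)
Conditions: HMDS, THF, 70 °C, then evaporation; n-BuLi, THF, −100 → −80 °C; Tf2O, −100 → 25 °C
Reagents that add atoms: hexamethyldisilazane, C[Si](C)(C)N[Si](C)(C)C; trifluoromethanesulfonic anhydride, O=S(=O)(OS(=O)(=O)C(F)(F)F)C(F)(F)F
Why: O-Silylation, Br/Li exchange with 1,3 O→C silyl shift (retro-Brook rearrangement) and triflation of the resulting phenolate is the standard one-flask route to o-(trimethylsilyl)aryl triflates; lithium and chlorine are meta to each other, so no premature elimination occurs.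

Step 8
Reactants: 6 2-[5-(benzyloxy)-2-bromo-3-methoxyphenyl]prop-2-enal; 12 4-(benzyloxy)-2-chloro-6-(trimethylsilyl)phenyl trifluoromethanesulfonate
Product: 16 7-(benzyloxy)-3-[5-(benzyloxy)-2-bromo-3-methoxyphenyl]-5-chloro-2H-chromene, via aryne 13 (not isolated), via benzoxete 14 (not isolated), via o-quinone methide 15 (not isolated)
Conditions: 6 (1.0 equiv), 12 (1.5 equiv, added over 2 h), CsF (3 equiv), MeCN, 25 °C
Reagents that add atoms: none
Why: Fluoride strips the silyl group of 12 and triflate leaves, giving aryne 13; the carbonyl oxygen of 6 attacks the aryne carbon meta to chlorine and the aryl anion, held next to the C–Cl bond, closes on the carbonyl carbon (formal [2+2], four-membered ring) to benzoxete 14, which opens in a 4π electrocyclic ring opening to o-quinone methide 15. In 15 the ring carbonyl, the exocyclic C4a=C4 bond and the C3=C2 vinyl group form a 1-oxatriene that closes the pyran ring E by thermal disrotatory oxa-6π electrocyclisation (O1–C2 bond), restoring the aromaticity of ring D. In one operation the aryl C8a–O1 and aryl C4a–C4 bonds are thus made and the former carbonyl oxygen is moved from C4 to C2. The closest known reaction type is the fluoride-induced annulation of arynes with α,β-unsaturated aldehydes to 2H-chromenes, together with the aryne/formamide [2+2] route to salicylaldehydes. No stereocentre is formed (C3 stays sp2 and is set in step 9). The step needs regioselectivity, secured by the inductive effect of the C5 chlorine (oxygen attacks the distal aryne carbon), and chemoselectivity for C=O over C=C, secured by the absence of allylic hydrogens (no ene reaction) and by the twisted, bromine-flanked styrene unit (no Diels–Alder reaction), while the intramolecular electrocyclisation should outrun capture of 15 by a second aryne.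

Step 9
Reactants: 16 7-(benzyloxy)-3-[5-(benzyloxy)-2-bromo-3-methoxyphenyl]-5-chloro-2H-chromene
Product: 17 (3R)-7-(benzyloxy)-3-[5-(benzyloxy)-2-bromo-3-methoxyphenyl]-5-chlorochromane
Conditions: H2 (50 bar), [Ir(cod)((S)-tBu-PHOX)]BArF (2 mol %; tBu-PHOX = 4-tert-butyl-2-[2-(diphenylphosphanyl)phenyl]-4,5-dihydrooxazole, BArF = tetrakis[3,5-bis(trifluoromethyl)phenyl]borate), CH2Cl2, 25 °C
Reagents that add atoms: none
Why: Iridium N,P-catalysed asymmetric hydrogenation of the trisubstituted cyclic olefin, a reaction type established for 3-aryl-2H-chromenes (isoflav-3-enes), sets C3 of ring E by catalyst control of the olefin face; Ar–Br, Ar–Cl and benzyl ethers are not touched by this homogeneous catalyst.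

Step 10
Reactants: 17 (3R)-7-(benzyloxy)-3-[5-(benzyloxy)-2-bromo-3-methoxyphenyl]-5-chlorochromane; 18 4-(benzyloxy)-2-hydroxybenzaldehyde
Product: 21 5-(benzyloxy)-2-[{4-(benzyloxy)-2-[(3R)-7-(benzyloxy)-5-chlorochroman-3-yl]-6-methoxyphenyl}(hydroxy)methyl]phenol (both carbinol epimers), via aryllithium 19 (not isolated), via sodium phenolate 20 (not isolated)
Conditions: 17, n-BuLi (1.05 equiv), THF, −78 °C; then 20 (from 18 and NaH, THF, 0 °C; 1.5 equiv), −78 → 0 °C; aq. NH4Cl
Reagents that add atoms: none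
Why: Br/Li exchange (Ar–Cl is inert at −78 °C) and 1,2-addition of the aryllithium to the phenolate-masked salicylaldehyde fix the C4–aryl bond regiospecifically at the position between OMe and the chromanyl group; the new carbinol centre is left uncontrolled because both epimers converge on the same o-quinone methide in step 14.

Step 11
Reactants: 22 3,4-dimethoxyphenol
Product: 23 2-bromo-4,5-dimethoxyphenol
Conditions: NBS (1.0 equiv), CH2Cl2, −78 → 0 °C
Reagents that add atoms: N-bromosuccinimide, O=C1CCC(=O)N1Br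
Why: Electrophilic bromination of the phenol at the ortho position that is para to a methoxy group; the other ortho site lies between two oxygen substituents and is more hindered.

Step 12
Reactants: 23 2-bromo-4,5-dimethoxyphenol
Product: 24 1-(benzyloxy)-2-bromo-4,5-dimethoxybenzene
Conditions: BnBr, K2CO3, DMF, 25 °C
Reagents that add atoms: benzyl bromide, BrCc1ccccc1
Why: Williamson ether synthesis; it protects the phenol that becomes the free 2-hydroxy group of ring B.

Step 13
Reactants: 24 1-(benzyloxy)-2-bromo-4,5-dimethoxybenzene; 25 2-[(E)-2-ethoxyethenyl]-4,4,5,5-tetramethyl-1,3,2-dioxaborolane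
Product: 26 1-(benzyloxy)-2-[(E)-2-ethoxyethenyl]-4,5-dimethoxybenzene
Conditions: Pd(PPh3)4 (5 mol %), K2CO3, 1,4-dioxane/H2O, 85 °C
Reagents that add atoms: none
Why: Suzuki–Miyaura coupling of the aryl bromide with the (E)-alkenylboronate proceeds with retention of olefin geometry and gives the E enol ether that carries ring B, C3 and C2.

Step 14
Reactants: 21 5-(benzyloxy)-2-[{4-(benzyloxy)-2-[(3R)-7-(benzyloxy)-5-chlorochroman-3-yl]-6-methoxyphenyl}(hydroxy)methyl]phenol; 26 1-(benzyloxy)-2-[(E)-2-ethoxyethenyl]-4,5-dimethoxybenzene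
Product: 28 (2S,3R,4S)-7-(benzyloxy)-3-[2-(benzyloxy)-4,5-dimethoxyphenyl]-4-{4-(benzyloxy)-2-[(3R)-7-(benzyloxy)-5-chlorochroman-3-yl]-6-methoxyphenyl}-2-ethoxychromane, via o-quinone methide 27 (not isolated)
Conditions: 26 (2 equiv), 3,3′-bis(2,4,6-triisopropylphenyl)-1,1′-binaphthyl-2,2′-diyl N-triflylphosphoramide (10 mol %; the enantiomer that delivers 28, to be assigned in a model run), 4 Å MS, CH2Cl2, −30 → 0 °C
Reagents that add atoms: none
Why: The chiral acid dehydrates the o-hydroxybenzhydrol to o-quinone methide 27 and holds it by hydrogen bonding/ion pairing while the enol ether adds in an inverse-electron-demand oxa-[4+2] cycloaddition, a known reaction type for in-situ o-quinone methides and electron-rich alkenes; C4 is set by catalyst control of the quinone methide face and C3 by the E geometry of 26 in the alkoxy-endo transition state (3,4-trans, 2,4-cis), while the ring E stereocentre is untouched.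

Step 15
Reactants: 28 (2S,3R,4S)-7-(benzyloxy)-3-[2-(benzyloxy)-4,5-dimethoxyphenyl]-4-{4-(benzyloxy)-2-[(3R)-7-(benzyloxy)-5-chlorochroman-3-yl]-6-methoxyphenyl}-2-ethoxychromane
Product: 29 (3R,4S)-7-(benzyloxy)-3-[2-(benzyloxy)-4,5-dimethoxyphenyl]-4-{4-(benzyloxy)-2-[(3R)-7-(benzyloxy)-5-chlorochroman-3-yl]-6-methoxyphenyl}chromane
Conditions: Et3SiH (5 equiv), BF3·OEt2 (2 equiv), CH2Cl2, −78 → −30 °C
Reagents that add atoms: none
Why: Ionic hydrogenation of the cyclic acetal: BF3 ionises the exocyclic C2–OEt bond and Et3SiH reduces the ring oxocarbenium ion, so C2 becomes CH2 while C3 and C4 keep the trans arrangement (also the thermodynamically favoured one) and benzyl ethers and Ar–Cl are inert at this temperature.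

Step 16
Reactants: 29 (3R,4S)-7-(benzyloxy)-3-[2-(benzyloxy)-4,5-dimethoxyphenyl]-4-{4-(benzyloxy)-2-[(3R)-7-(benzyloxy)-5-chlorochroman-3-yl]-6-methoxyphenyl}chromane
Product: 30 (3R,4S)-3-(2-hydroxy-4,5-dimethoxyphenyl)-4-{4-hydroxy-2-[(3R)-7-hydroxychroman-3-yl]-6-methoxyphenyl}chroman-7-ol (target)
Conditions: H2 (3 bar), Pd(OH)2/C, NaOAc, THF/MeOH, 25 °C
Reagents that add atoms: none
Why: Heterogeneous hydrogenolysis cleaves the four benzyl ethers and the aryl C–Cl bond (acetate takes up HCl), whereas the alkyl aryl ether bonds of rings C and E and the diarylmethine C4 are stable, so the three stereocentres are untouched.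

**Compound list**
1 | 3-hydroxy-5-methoxybenzaldehyde | COc1cc(O)cc(C=O)c1 | starting material
2 | 2-bromo-5-hydroxy-3-methoxybenzaldehyde | COc1cc(O)cc(C=O)c1Br | intermediate
3 | 5-(benzyloxy)-2-bromo-3-methoxybenzaldehyde | COc1cc(OCc2ccccc2)cc(C=O)c1Br | intermediate
4 | 5-(benzyloxy)-2-bromo-1-methoxy-3-(2-methoxyethenyl)benzene (E/Z mixture) | COC=Cc1cc(OCc2ccccc2)cc(OC)c1Br | intermediate
5 | 2-[5-(benzyloxy)-2-bromo-3-methoxyphenyl]acetaldehyde | O=CCc1cc(OCc2ccccc2)cc(OC)c1Br | intermediate
6 | 2-[5-(benzyloxy)-2-bromo-3-methoxyphenyl]prop-2-enal | C=C(C=O)c1cc(OCc2ccccc2)cc(OC)c1Br | intermediate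
7 | 4-(benzyloxy)phenol | Oc1ccc(OCc2ccccc2)cc1 | starting material
8 | 4-(benzyloxy)-2-chlorophenol | Oc1ccc(OCc2ccccc2)cc1Cl | intermediate
9 | 4-(benzyloxy)-2-bromo-6-chlorophenol | Oc1c(Cl)cc(OCc2ccccc2)cc1Br | intermediate
10 | [4-(benzyloxy)-2-bromo-6-chlorophenoxy]trimethylsilane | C[Si](C)(C)Oc1c(Cl)cc(OCc2ccccc2)cc1Br | intermediate
11 | lithium 4-(benzyloxy)-2-chloro-6-(trimethylsilyl)phenolate | [Li+].[O-]c1c(Cl)cc(OCc2ccccc2)cc1[Si](C)(C)C | intermediate
12 | 4-(benzyloxy)-2-chloro-6-(trimethylsilyl)phenyl trifluoromethanesulfonate | C[Si](C)(C)c1cc(OCc2ccccc2)cc(Cl)c1OS(=O)(=O)C(F)(F)F | intermediate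
13 | 5-(benzyloxy)-3-chloro-1,2-didehydrobenzene (aryne) | ClC1=CC(OCc2ccccc2)=CC#C1 | intermediate
14 | 5-(benzyloxy)-2-{1-[5-(benzyloxy)-2-bromo-3-methoxyphenyl]ethenyl}-3-chloro-2H-benzo[b]oxete | Clc1cc(OCc2ccccc2)cc2OC(c12)C(=C)c1cc(OCc2ccccc2)cc(OC)c1Br | intermediate
15 | 3-(benzyloxy)-6-{2-[5-(benzyloxy)-2-bromo-3-methoxyphenyl]prop-2-en-1-ylidene}-5-chlorocyclohexa-2,4-dien-1-one | O=C1C=C(OCc2ccccc2)C=C(Cl)C1=CC(=C)c1cc(OCc2ccccc2)cc(OC)c1Br | intermediate
16 | 7-(benzyloxy)-3-[5-(benzyloxy)-2-bromo-3-methoxyphenyl]-5-chloro-2H-chromene | Clc1cc(OCc2ccccc2)cc2OCC(=Cc12)c1cc(OCc2ccccc2)cc(OC)c1Br | intermediate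
17 | (3R)-7-(benzyloxy)-3-[5-(benzyloxy)-2-bromo-3-methoxyphenyl]-5-chlorochromane | COc1cc(OCc2ccccc2)cc([C@@H]2COc3cc(OCc4ccccc4)cc(Cl)c3C2)c1Br | intermediate
18 | 4-(benzyloxy)-2-hydroxybenzaldehyde | O=Cc1ccc(OCc2ccccc2)cc1O | starting material
19 | {4-(benzyloxy)-2-[(3R)-7-(benzyloxy)-5-chlorochroman-3-yl]-6-methoxyphenyl}lithium | COc1cc(OCc2ccccc2)cc([C@@H]2COc3cc(OCc4ccccc4)cc(Cl)c3C2)c1[Li] | intermediate
20 | sodium 5-(benzyloxy)-2-formylphenolate | [Na+].[O-]c1cc(OCc2ccccc2)ccc1C=O | intermediate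
21 | 5-(benzyloxy)-2-[{4-(benzyloxy)-2-[(3R)-7-(benzyloxy)-5-chlorochroman-3-yl]-6-methoxyphenyl}(hydroxy)methyl]phenol (both carbinol epimers) | COc1cc(OCc2ccccc2)cc([C@@H]2COc3cc(OCc4ccccc4)cc(Cl)c3C2)c1C(O)c1ccc(OCc2ccccc2)cc1O | intermediate
22 | 3,4-dimethoxyphenol | COc1ccc(O)cc1OC | starting material
23 | 2-bromo-4,5-dimethoxyphenol | COc1cc(O)c(Br)cc1OC | intermediate
24 | 1-(benzyloxy)-2-bromo-4,5-dimethoxybenzene | COc1cc(Br)c(OCc2ccccc2)cc1OC | intermediate
25 | 2-[(E)-2-ethoxyethenyl]-4,4,5,5-tetramethyl-1,3,2-dioxaborolane | CCO/C=C/B1OC(C)(C)C(C)(C)O1 | starting material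
26 | 1-(benzyloxy)-2-[(E)-2-ethoxyethenyl]-4,5-dimethoxybenzene | CCO/C=C/c1cc(OC)c(OC)cc1OCc1ccccc1 | intermediate
27 | 3-(benzyloxy)-6-({4-(benzyloxy)-2-[(3R)-7-(benzyloxy)-5-chlorochroman-3-yl]-6-methoxyphenyl}methylidene)cyclohexa-2,4-dien-1-one | O=C1C=C(OCc2ccccc2)C=CC1=Cc1c(OC)cc(OCc2ccccc2)cc1[C@@H]1COc2cc(OCc3ccccc3)cc(Cl)c2C1 | intermediate
28 | (2S,3R,4S)-7-(benzyloxy)-3-[2-(benzyloxy)-4,5-dimethoxyphenyl]-4-{4-(benzyloxy)-2-[(3R)-7-(benzyloxy)-5-chlorochroman-3-yl]-6-methoxyphenyl}-2-ethoxychromane | COc1cc(OCc2ccccc2)c([C@@H]2[C@@H](OCC)Oc3cc(OCc4ccccc4)ccc3[C@H]2c2c(OC)cc(OCc3ccccc3)cc2[C@@H]2COc3cc(OCc4ccccc4)cc(Cl)c3C2)cc1OC | intermediate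
29 | (3R,4S)-7-(benzyloxy)-3-[2-(benzyloxy)-4,5-dimethoxyphenyl]-4-{4-(benzyloxy)-2-[(3R)-7-(benzyloxy)-5-chlorochroman-3-yl]-6-methoxyphenyl}chromane | COc1cc(OCc2ccccc2)c([C@@H]2COc3cc(OCc4ccccc4)ccc3[C@H]2c2c(OC)cc(OCc3ccccc3)cc2[C@@H]2COc3cc(OCc4ccccc4)cc(Cl)c3C2)cc1OC | intermediate
30 | (3R,4S)-3-(2-hydroxy-4,5-dimethoxyphenyl)-4-{4-hydroxy-2-[(3R)-7-hydroxychroman-3-yl]-6-methoxyphenyl}chroman-7-ol | COc1cc(O)c([C@@H]2COc3cc(O)ccc3[C@H]2c2c(OC)cc(O)cc2[C@@H]2COc3cc(O)ccc3C2)cc1OC | target

**Totals**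
Total step count: 16. Longest linear sequence: 10 steps (steps 1–4, 8–10, 14–16).

**Three steps most likely to fail**

1. Step 8 (key step). What may go wrong: the labile 2-arylacrolein oligomerises or is consumed by Diels–Alder or anionic pathways faster than its carbonyl group captures the aryne, or the o-quinone methide is intercepted by a second aryne before it electrocyclises. The fallback sets out from 12 and 5 and comes back to the route at 16; it keeps the aryne carbonyl [2+2] but uses a robust carbonyl partner and closes the pyran ring stepwise. The aryne is generated from 12 (CsF) in N,N-dimethylformamide, which acts as the carbonyl partner in large excess; aqueous work-up of the adduct should give 4-(benzyloxy)-2-chloro-6-hydroxybenzaldehyde F1 with the same regiochemistry (oxygen meta to chlorine). Aldehyde 5 is oxidised (NaClO2, NaH2PO4, 2-methylbut-2-ene; Pinnick oxidation) to 2-[5-(benzyloxy)-2-bromo-3-methoxyphenyl]acetic acid F2. Perkin condensation of F1 with F2 (Ac2O, Et3N, 110 °C) should give 7-(benzyloxy)-3-[5-(benzyloxy)-2-bromo-3-methoxyphenyl]-5-chloro-2H-chromen-2-one F3. Excess DIBAL-H (CH2Cl2, −78 → 0 °C) reduces the lactone to 5-(benzyloxy)-2-{(1Z)-2-[5-(benzyloxy)-2-bromo-3-methoxyphenyl]-3-hydroxyprop-1-en-1-yl}-3-chlorophenol F4, and Mitsunobu cyclodehydration (PPh3, DIAD, THF) closes ring E to 16.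

2. Step 14. What may go wrong: carbon–carbon bond formation at the crowded, strongly stabilised benzhydryl centre is so slow that hydrolysis or oligomerisation of the enol ether takes over, or facial selectivity is poor in a mismatched pairing with the ring E stereocentre. The fallback sets out from 21 and 26 and comes back at 29; it changes the activation mode from acid catalysis of the electrophile to enamine activation of the nucleophile and makes C3 epimerisable. Enol ether 26 is hydrolysed (aq. HCl, THF) to 2-[2-(benzyloxy)-4,5-dimethoxyphenyl]acetaldehyde F5. Diol 21 is converted with sodium 4-methylbenzenesulfinate and TsOH (CH2Cl2) into 5-(benzyloxy)-2-[{4-(benzyloxy)-2-[(3R)-7-(benzyloxy)-5-chlorochroman-3-yl]-6-methoxyphenyl}(4-methylbenzenesulfonyl)methyl]phenol F6. Aqueous NaHCO3 releases the o-quinone methide from F6 in the presence of F5 and α,α-diphenylprolinol trimethylsilyl ether (20 mol %, enantiomer giving the (4S) product); enamine Michael addition and hemiacetalisation should give (3R,4S)-7-(benzyloxy)-3-[2-(benzyloxy)-4,5-dimethoxyphenyl]-4-{4-(benzyloxy)-2-[(3R)-7-(benzyloxy)-5-chlorochroman-3-yl]-6-methoxyphenyl}chroman-2-ol F7. Its C4 is fixed by the shielded enamine face and its C3, α to the masked aldehyde, equilibrates to the 3,4-trans arrangement. Et3SiH/BF3·OEt2 (CH2Cl2, −78 °C) reduces the lactol to 29.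

3. Step 10. What may go wrong: protonation or decomposition of the hindered aryllithium outruns its addition to the electron-rich, phenolate-deactivated aldehyde. The fallback sets out from 17 and 18 and comes back at 21; it replaces the unprotected anionic coupling by a protect–couple–deprotect sequence with a fully electrophilic aldehyde. Aldehyde 18 is silylated (TBSCl, imidazole, DMF) to 4-(benzyloxy)-2-[(tert-butyldimethylsilyl)oxy]benzaldehyde F8. Aryllithium 19 (from 17 and n-BuLi, THF, −78 °C) is added to F8 and the alkoxide is quenched cold with AcOH, before silyl migration, to give {4-(benzyloxy)-2-[(3R)-7-(benzyloxy)-5-chlorochroman-3-yl]-6-methoxyphenyl}{4-(benzyloxy)-2-[(tert-butyldimethylsilyl)oxy]phenyl}methanol F9. Bu4NF/AcOH (THF, 0 °C) cleaves the silyl ether to 21.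

Further compounds
F1 | step 8 | 4-(benzyloxy)-2-chloro-6-hydroxybenzaldehyde | O=Cc1c(O)cc(OCc2ccccc2)cc1Cl
F2 | step 8 | 2-[5-(benzyloxy)-2-bromo-3-methoxyphenyl]acetic acid | OC(=O)Cc1cc(OCc2ccccc2)cc(OC)c1Br
F3 | step 8 | 7-(benzyloxy)-3-[5-(benzyloxy)-2-bromo-3-methoxyphenyl]-5-chloro-2H-chromen-2-one | O=C1Oc2cc(OCc3ccccc3)cc(Cl)c2C=C1c1cc(OCc2ccccc2)cc(OC)c1Br
F4 | step 8 | 5-(benzyloxy)-2-{(1Z)-2-[5-(benzyloxy)-2-bromo-3-methoxyphenyl]-3-hydroxyprop-1-en-1-yl}-3-chlorophenol | OC/C(c1cc(OCc2ccccc2)cc(OC)c1Br)=C\c1c(O)cc(OCc2ccccc2)cc1Cl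
F5 | step 14 | 2-[2-(benzyloxy)-4,5-dimethoxyphenyl]acetaldehyde | COc1cc(CC=O)c(OCc2ccccc2)cc1OC
F6 | step 14 | 5-(benzyloxy)-2-[{4-(benzyloxy)-2-[(3R)-7-(benzyloxy)-5-chlorochroman-3-yl]-6-methoxyphenyl}(4-methylbenzenesulfonyl)methyl]phenol | COc1cc(OCc2ccccc2)cc([C@@H]2COc3cc(OCc4ccccc4)cc(Cl)c3C2)c1C(c1ccc(OCc2ccccc2)cc1O)S(=O)(=O)c1ccc(C)cc1
F7 | step 14 | (3R,4S)-7-(benzyloxy)-3-[2-(benzyloxy)-4,5-dimethoxyphenyl]-4-{4-(benzyloxy)-2-[(3R)-7-(benzyloxy)-5-chlorochroman-3-yl]-6-methoxyphenyl}chroman-2-ol | COc1cc(OCc2ccccc2)c([C@@H]2C(O)Oc3cc(OCc4ccccc4)ccc3[C@H]2c2c(OC)cc(OCc3ccccc3)cc2[C@@H]2COc3cc(OCc4ccccc4)cc(Cl)c3C2)cc1OC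
F8 | step 10 | 4-(benzyloxy)-2-[(tert-butyldimethylsilyl)oxy]benzaldehyde | O=Cc1ccc(OCc2ccccc2)cc1O[Si](C)(C)C(C)(C)C
F9 | step 10 | {4-(benzyloxy)-2-[(3R)-7-(benzyloxy)-5-chlorochroman-3-yl]-6-methoxyphenyl}{4-(benzyloxy)-2-[(tert-butyldimethylsilyl)oxy]phenyl}methanol | COc1cc(OCc2ccccc2)cc([C@@H]2COc3cc(OCc4ccccc4)cc(Cl)c3C2)c1C(O)c1ccc(OCc2ccccc2)cc1O[Si](C)(C)C(C)(C)C
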